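In a one-step world substrate turns into target and the flask needs no clock, but the earlier runs showed me a second step, so I followed a run slowly and reckoned from there.

| flask | substrate | reagent in the second phase | temperature | remark | time | volume of the second phase over the first |
|---|---|---|---|---|---|---|
| dusk | 0.35 M (in portions, 4) | 4 equiv | 65 °C | run made earlier; portions every 6.0 h |  |  |
| dawn | 0.55 M (in portions, 4) | 4 equiv | 95 °C | run made earlier; portions every 6.0 h |  |  |
| noon | 0.25 M (in portions, 4) | 6 equiv | 65 °C | run made earlier; portions every 6.0 h |  |  |
| blue | 0.25 M (in portions, 4) | 4.00 equiv | 100 °C | the portions of substrate follow each other after 6.0 h, the first at the start | 8.0 d | 1.0 |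
| violet | 0.25 M (in portions, 4) | 4.00 equiv | 70 °C | the portions of substrate follow each other after 6.0 h, the first at the start | 8.0 d | 1.0 |
| amber | 0.25 M (in portions, 4) | 4.00 equiv | 80 °C | the portions of substrate follow each other after 6.0 h, the first at the start | 8.0 d | 1.0 |
| green | 0.25 M (in portions, 4) | 4.00 equiv | 85 °C | the portions of substrate follow each other after 6.0 h, the first at the start | 8.0 d | 1.0 |
| teal | 0.25 M (in portions, 4) | 4.00 equiv | 120 °C | the portions of substrate follow each other after 6.0 h, the first at the start | 8.0 d | 1.0 |

- dusk (time / d: target / %, decomposed product / %, substrate / %): 3.00: 99.9, 1.6, 0.2; 10.0: 97.3, 0, 0.3; 15.0: 97.3, 2.0, 0; 25.0: 98.2, 5.1, 0; 30.0: 96.9, 3.5, 0.8; 50.0: 94.6, 8.2, 0; 60.0: 91.9, 8.0, 1.7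
- dawn (time / d: target / %, decomposed product / %, substrate / %): 0.833: 99.6, 2.1, 0; 1.25: 95.8, 2.6, 0; 1.67: 92.9, 6.2, 0; 2.50: 89.5, 10.9, 1.0; 4.00: 81.5, 16.3, 0; 6.00: 71.8, 26.1, 0; 10.0: 58.7, 40.2, 0
- noon (time / d: target / %, decomposed product / %, substrate / %): 5.00: 98.7, 2.0, 0; 15.0: 97.8, 0.6, 0.1; 25.0: 96.8, 4.0, 0; 30.0: 96.0, 3.5, 0; 60.0: 92.6, 6.0, 0

(readings scatter by 1 percentage point)

- charges count per volume of the first phase; a concentration in a rate is the amount of a species over the volume of its own phase; every rate counts per litre of the first phase
- the earlier runs hold the two phases in the same ratio of volumes as the flask asked about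
- a reading or a percentage of target counts all its forms, free or not

1. all flasks from highest to lowest share of target in all that became target or decomposed product, at 8.0 d (blue / violet / amber / green / teal)
2. the share of target in all that became target or decomposed product of the flask you put first, at 8.0 d
3. the share of target in all that became target or decomposed product of the flask you put last, at 8.0 d

Substrate is the limiting reagent, set against 4.00 equiv of reagent in the second phase, so I wrote its balance: the charge equals substrate plus target in all its forms plus decomposed product. In the first instants the portions arrive 6.0 h apart, so the charge enters on average 9.00 h after the start, and the dusk run at 65 °C already read 0.2% of substrate at 3.00 d. In the middle, with the dawn run reading substrate at 0%, the balance has two terms, and that run closes it at 98.9% at 10.0 d. That loss looked first order: its dawn constant read 0.0564 d⁻¹ at 4.00 d and 0.0553 d⁻¹ at 10.0 d.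

At the cool end the dusk and noon runs read 91.9% and 92.6% of target at 60.0 d, which is within the scatter although their reagent differs, and together they gave 0.00135 d⁻¹. The two temperatures then gave an activation temperature of 15400 K. I therefore took the share of target at the end of each asked flask as the exponential of minus the loss constant times the mean age of the target, here 7.62 d. For violet, the loss constant, meaning the first-order rate per day at which target, free or not, becomes decomposed product, came to 0.00263 d⁻¹. Its half-life of 264 d is longer than that age. I reckoned violet at 98.0%, amber, from a loss constant of 0.00936 d⁻¹, at 93.1%, green at 87.7%, blue at 47.7%, and teal, far beyond the runs, at 0.239%, so violet stood higher than the others and teal lower.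

The forecast gave violet > amber > green > blue > teal, with 98.1% and 0.2%, saying “The order simply follows temperature”. The simulation gave violet > amber > green > blue > teal, with 98.1% for violet, 93.2% for amber, 87.8% for green, 47.8% for blue and 0.243% for teal.

    reagent in the reaction phase ⇌ reagent in the second phase, rate k1*([reagent in the reaction phase] - [reagent in the second phase]/K1) per volume of the first phase (partition coefficient = 0.490, kL = 0.0300 h⁻¹)
    substrate + reagent in the reaction phase → target (k = 6.10 L mol⁻¹ h⁻¹, Ea = 89.0 kJ mol⁻¹)
    target ⇌ product in the second phase, rate k3*([target] - [product in the second phase]/K3) per volume of the first phase (partition coefficient = 0.280, kL = 1.30 h⁻¹)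
    target → decomposed product (k = 0.00520 h⁻¹, Ea = 128 kJ mol⁻¹)
    (constants at 100 °C)

The length of the wait counts for violet: read at 80.0 d instead of 8.0 d, its share falls from 98.1% to 81.1%, a drop of 17 percentage points. The loss constant kept for violet, 0.00263 d⁻¹, taken over that longer age, gives 81.1%. For amber the same reckoning from 0.00936 d⁻¹ gives 47.5%, and amber stands at 47.3% of target at 80.0 d.

The numbers in the tables were computed from invented constants; scatter was added.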